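## The problem

The target is a heliangolide-type germacranolide. A ten-membered carbocycle (C1–C10) is trans-fused at C6–C7 to an α-methylene-γ-butyrolactone. It carries a Z-configured trisubstituted C4=C5 alkene, a trans 1,10-epoxide and two different esters: an (R)-2-methylbutanoate on O3 and a (2R,3S)-2,3-dimethyloxirane-2-carboxylate on O8.

Six stereocentres lie on the ring (C1, C3, C6, C7, C8, C10) and three in the acyl groups. C6 can control C7 through the five-membered ring. C3 and the C1/C10 pair are too far from C6/C7 to be relayed in an open chain, so they need reagent control or the conformation of the closed ring.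

The ten-membered ring is the bottleneck. Whichever bond closes it, the Z-C4=C5 alkene and the E-C1=C10 alkene (or its epoxide) must come out with defined geometry. The two hydroxyls O3 and O8 must also be told apart.

Several groups are fragile:
- The exocyclic methylene is a Michael acceptor and migrates into the ring once C7–H is acidified.
- The trisubstituted epoxide opens transannularly under acid.
- The esters and the lactone are base-labile.
- A C8 carbonyl sits β to the lactone oxygen on C6 and β to any oxygen on C10.

The enabling feature is C7. As the lactone β-carbon it is bonded to C6, C8 and C11. A butenolide that already carries C6 therefore offers C7 to a C8 acyl-anion equivalent, and the enolate formed at C11 can take the C13 carbon in the same operation.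

## Retrosynthesis

**C3 ester.** Target 33 is cut at the O3–acyl bond to the macrocyclic alcohol 30 and (R)-2-methylbutanoic acid 31. Acylating last keeps a free allylic hydroxyl for the ring closure and removes one ester from every earlier basic or reducing step. The forward reaction only needs a mild carbodiimide coupling that leaves the epoxide and the Michael acceptor alone.

**Ring closure at C4=C5.** Alcohol 30 is cut at C4=C5 to diene 29 by ring-closing metathesis. C4 comes from the side arm and C5 from the lactone fragment, so this is the one ring bond that joins them. The neighbouring cuts (C5–C6, C3–C4) would break up the butenolide or the arm. The forward step must close a strained ring with Z geometry. It also fixes the order of events: with C1=C10 still present, a ruthenium carbene at C5 would close the six-membered ring C5–C10 and expel C1–C4. The alkene is therefore already an epoxide in 29.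

**Epoxide and methylene.** Diene 29 comes from triene 28 by Shi epoxidation of the only electron-rich trisubstituted alkene. Because the chain is still open, C1 and C10 are set by the catalyst and not by an unknown ring conformation. Triene 28 comes from Mannich base 26 by quaternisation–elimination through 27. The amine must go before the oxidation and the metathesis, but only after C8 has ceased to be a ketone, otherwise C7–H would allow the methylene to migrate.

**C8 ester and the two oxygens.** Amine 26 is the desilylated form of 25, which is cut at O8 to alcohol 20 and epoxy acid 23. O3 stays silylated until O8 is acylated, which distinguishes the two hydroxyls. Acid 23 is traced through epoxy alcohol 22 to tiglyl alcohol 21 by Sharpless epoxidation and oxidation. This is preferred to a late epoxidation of a tiglate ester, which would have no facial control.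

**C8 carbinol.** Alcohol 20 comes from ketone 19 by a catalyst-controlled reduction, and 19 from dithiane 18. The dithiane is what allows C8 to act as a nucleophile. The ketone is kept for one step only.

**C5 vinyl group.** Vinyl lactone 18 is traced through aldehyde 17 and alcohol 16 to the bis-silyl ether 15. A vinyl butenolide would be too acidic at C6 and would shield the ring face less well. The forward steps need a primary/secondary silyl ether distinction and an olefination that does not epimerise C6.

**Key disconnection.** Compound 15 is cut at C7–C8 and C11–C13 into dithiane 9, butenolide 11 and Eschenmoser's salt 12. Three components and two bonds replace a longer linear build-up, and C7 is set by C6. The forward reaction must be 1,4-selective and anti to the C6 substituent.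

**The arm.** Dithiane 9 is cut at C8–C9 into 1,3-dithiane 7 (as its anion 8) and allylic bromide 6. Bromide 6 goes back through alcohol 5 and enal 4 to silyl ether 3 and methacrolein 1 by cross-metathesis, which gives the E-trisubstituted alkene directly. Silyl ether 3 comes from alcohol 2, and 2 from 1 by asymmetric allylboration, which sets C3.

**The acceptor.** Butenolide 11 is the silyl ether of commercial 10, whose stereocentre becomes C6.

## Roads not taken

Alternative 1: The cut is C7–C11 together with the lactone closure, made on a finished ten-membered ring. A C7 radical, formed from either xanthate epimer, adds 5-exo-dig to a C6 propiolate, and the vinyl radical takes hydrogen to give A1.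
- Merits: the methylene lactone appears directly, with no amine mask, no dithiane removal and no C8 reduction. It is stereoconvergent at C7, and A1 already carries the C3 ester, so the end game is short.
- Weak points: the ten-membered ring with its C3, C6, C7 and C8 oxygens and both alkenes must exist first, so the hardest problem is only moved. The C7 radical sits across the ring from C1=C10, so transannular addition and hydrogen shifts compete. The trans fusion depends on the conformation of a flexible ring.
- Comparison: Alternative 1 is better in step count after ring closure and never exposes a masked methylene to many steps. The chosen plan sets against this a C6 from the chiral pool, a C7 fixed by anti addition before any ring exists, and one convergent step that gathers C5–C13 with the whole arm.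

Alternative 2: The cut is C8–C9, with the ten-membered ring traced back to a six-membered one. An anionic oxy-Cope rearrangement of a cyclohexenol alkoxide forms C8–C9, cleaves the ring bond and gives dienone A2.
- Merits: ring expansion is the most dependable entry to a ten-membered ring and needs no high dilution. The E-C1=C10 alkene follows from a chair transition state, the Z-C4=C5 alkene is inherited from the cyclohexene, and C8 is set in the same event.
- Weak points: A2 stops at the C6 ketone. C11–C13 still have to be attached at C7 and C6 reduced on a flexible (E,Z)-cyclodecadienone, with competing enolisation towards C5, transannular reactions, and C6/C7 configurations left to ring conformation.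
- Comparison: for forming the ring, Alternative 2 is better than the chosen plan, and this is conceded. The chosen plan answers with secure lactone stereochemistry (C6 and C7 fixed first) and independent reagent control of C3, C8 and C1/C10. Its price is a risky metathesis.

Alternative 3: The cut is C5–C6 plus the lactone C–O bond. A chromium/nickel-mediated Nozaki–Hiyama–Kishi coupling adds the alkenyl metal from a Z-C5 iodide to a C6 aldehyde, and the alkoxide lactonises to A3.
- Merits: the macrocyclisation is an irreversible C–C bond formation with a good record for ten-membered rings. The Z geometry is fixed before ring closure, one operation forms both rings, and no metathesis catalyst meets C1=C10, so the epoxide could be left to the end.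
- Weak points: C6 is created in the macrocyclisation, so the trans lactone is not assured. C7 is α to the aldehyde and can epimerise. The open-chain precursor is long and linear, and the methylene must still be added to A3.
- Comparison: the ring closure of Alternative 3 is probably more reliable than the metathesis chosen here. The chosen plan offers instead C6/C7 control from the chiral pool, a three-component assembly, and the C13 carbon already in place when the ring closes.

Key step: step 8

Assumption: germacranolide numbering is used for all intermediates, and C11 of compounds 15–27 is left unassigned because step 18 erases it.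

## Route

Step 1
Reactants: 1 2-methylprop-2-enal (methacrolein)
Product: 2 (3S)-2-methylhexa-1,5-dien-3-ol
Conditions: (−)-Ipc2B(allyl) (reagent derived from (+)-α-pinene), Et2O, −78 °C; then NaOH, H2O2, 0 °C → rt
Reagents that add atoms: (−)-B-allyldiisopinocampheylborane, C=CCB([C@@H]1C[C@@H]2C[C@H]([C@H]1C)C2(C)C)[C@@H]1C[C@@H]2C[C@H]([C@H]1C)C2(C)C
Why: Brown asymmetric allylboration through a closed chair transition state; the reagent from (+)-α-pinene should deliver allyl to the Si face of the enal and set C3 as S.

Step 2
Reactants: 2 (3S)-2-methylhexa-1,5-dien-3-ol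
Product: 3 (3S)-3-(tert-butyldimethylsilyloxy)-2-methylhexa-1,5-diene
Conditions: TBSCl, imidazole, DMF, 0 °C → rt
Reagents that add atoms: tert-butyldimethylsilyl chloride, C[Si](C)(Cl)C(C)(C)C
Why: Standard silylation; the ether protects O3 through the organolithium steps and marks it as the later-acylated oxygen.

Step 3
Reactants: 3 (3S)-3-(tert-butyldimethylsilyloxy)-2-methylhexa-1,5-diene; 1 methacrolein (excess)
Product: 4 (2E,5S)-5-(tert-butyldimethylsilyloxy)-2,6-dimethylhepta-2,6-dienal
Conditions: second-generation Grubbs catalyst [(H2IMes)(PCy3)Cl2Ru=CHPh] (5 mol%), CH2Cl2, 40 °C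
Reagents that add atoms: none
Why: Olefin cross-metathesis of a monosubstituted alkene with excess methacrolein, which should give the E-enal (the future E-C1=C10) under thermodynamic control; the hindered isopropenyl silyl ether should stay out of the catalytic cycle.

Step 4
Reactants: 4 (2E,5S)-5-(tert-butyldimethylsilyloxy)-2,6-dimethylhepta-2,6-dienal
Product: 5 (2E,5S)-5-(tert-butyldimethylsilyloxy)-2,6-dimethylhepta-2,6-dien-1-ol
Conditions: NaBH4, CeCl3·7H2O, MeOH, 0 °C
Reagents that add atoms: none
Why: Luche 1,2-reduction of the enal; no stereocentre is formed and the alkene geometry is untouched.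

Step 5
Reactants: 5 (2E,5S)-5-(tert-butyldimethylsilyloxy)-2,6-dimethylhepta-2,6-dien-1-ol
Product: 6 (2E,5S)-1-bromo-5-(tert-butyldimethylsilyloxy)-2,6-dimethylhepta-2,6-diene
Conditions: CBr4, PPh3, CH2Cl2, 0 °C
Reagents that add atoms: carbon tetrabromide, BrC(Br)(Br)Br
Why: Appel bromination of a primary allylic alcohol under neutral conditions; silyl ether and alkene geometry should be retained.

Step 6
Reactants: 7 1,3-dithiane; 6 (2E,5S)-1-bromo-5-(tert-butyldimethylsilyloxy)-2,6-dimethylhepta-2,6-diene
Product: 9 2-[(2E,5S)-5-(tert-butyldimethylsilyloxy)-2,6-dimethylhepta-2,6-dien-1-yl]-1,3-dithiane, via 2-lithio-1,3-dithiane 8 (not isolated)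
Conditions: 7, n-BuLi, THF, −30 °C; then 6, −78 → −20 °C
Reagents that add atoms: none
Why: Corey–Seebach alkylation; the lithiated dithiane displaces the primary allylic bromide by SN2 and installs C8 as a masked acyl anion next to the C9–C4 chain.

Step 7
Reactants: 10 (5S)-5-(hydroxymethyl)furan-2(5H)-one
Product: 11 (5S)-5-[(tert-butyldimethylsilyloxy)methyl]furan-2(5H)-one
Conditions: TBSCl, imidazole, CH2Cl2, 0 °C → rt
Reagents that add atoms: tert-butyldimethylsilyl chloride, C[Si](C)(Cl)C(C)(C)C
Why: Standard silylation; the bulky silyloxymethyl group on the future C6 shields one face of the butenolide.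

Step 8
Reactants: 9 2-[(2E,5S)-5-(tert-butyldimethylsilyloxy)-2,6-dimethylhepta-2,6-dien-1-yl]-1,3-dithiane; 11 (5S)-5-[(tert-butyldimethylsilyloxy)methyl]furan-2(5H)-one; 12 N,N-dimethylmethyleneiminium iodide (Eschenmoser's salt)
Product: 15 (4S,5S)-5-[(tert-butyldimethylsilyloxy)methyl]-3-[(dimethylamino)methyl]-4-{2-[(2E,5S)-5-(tert-butyldimethylsilyloxy)-2,6-dimethylhepta-2,6-dien-1-yl]-1,3-dithian-2-yl}oxolan-2-one (6,7-trans; C11 epimers), via lithiated dithiane 13 (not isolated), via lithium lactone enolate 14 (not isolated)
Conditions: 9, n-BuLi, THF, −30 °C; HMPA, then 11, −78 °C; then 12, −78 °C → rt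
Reagents that add atoms: none
Why: This is a tandem Michael addition–Mannich trapping, and the closest known reaction type is the conjugate addition of lithiated 1,3-dithianes to 5-substituted furan-2(5H)-ones with capture of the lactone enolate by an electrophile. n-BuLi removes the C8 hydrogen of 9, and in THF–HMPA the soft, solvent-separated anion 13 should add 1,4 to 11 and form C7–C8. Attack should occur on the butenolide face opposite the C6 silyloxymethyl group, so C7 is set trans to C6 by the chiral-pool centre. The lithium enolate 14 is then aminomethylated at C11 by the iminium ion of 12, which forms C11–C13; approach anti to the dithianyl group should favour the 7,11-trans epimer, but C11 is erased in step 18. No ring is closed in this step. The step needs 1,4-addition to win over 1,2-addition and over deprotonation of 11 at C6, which the polar cosolvent, the low temperature and the sulfur-stabilised anion are meant to secure. It also needs anti facial selectivity, which the C6 substituent secures. The C3 silyl ether and both alkenes of the arm are spectators.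

Step 9
Reactants: 15 trans-lactone Mannich base (bis-silyl ether)
Product: 16 (4S,5S)-5-(hydroxymethyl) analogue of 15 (C5 primary alcohol; C3 silyl ether retained)
Conditions: HF·pyridine, pyridine, THF, 0 °C
Reagents that add atoms: none
Why: Buffered HF·pyridine at 0 °C should cleave the primary silyl ether selectively over the secondary allylic one; dithiane, amine and lactone are inert.

Step 10
Reactants: 16 C5 primary alcohol
Product: 17 (2S,3S)-4-[(dimethylamino)methyl]-3-{2-[(2E,5S)-5-(tert-butyldimethylsilyloxy)-2,6-dimethylhepta-2,6-dien-1-yl]-1,3-dithian-2-yl}-5-oxooxolane-2-carbaldehyde (C5 aldehyde)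
Conditions: SO3·pyridine, DMSO, i-Pr2NEt, CH2Cl2, 0 °C
Reagents that add atoms: none
Why: Parikh–Doering oxidation; activated DMSO does not touch the dithiane or the tertiary amine, and the low temperature limits epimerisation of the α-acyloxy aldehyde, which is used crude.

Step 11
Reactants: 17 C5 aldehyde
Product: 18 (4S,5R)-3-[(dimethylamino)methyl]-5-ethenyl-4-{2-[(2E,5S)-5-(tert-butyldimethylsilyloxy)-2,6-dimethylhepta-2,6-dien-1-yl]-1,3-dithian-2-yl}oxolan-2-one (C6 vinyl lactone)
Conditions: Ph3PCH3Br, KHMDS, THF, −78 → 0 °C
Reagents that add atoms: methyltriphenylphosphonium bromide, C[P+](c1ccccc1)(c1ccccc1)c1ccccc1.[Br-]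
Why: Wittig methylenation with the non-stabilised ylide at low temperature; the lactone, dithiane and amine are inert to the ylide and C6 should keep its configuration.

Step 12
Reactants: 18 C6 vinyl lactone (dithiane)
Product: 19 (4S,5R)-4-[(3E,6S)-6-(tert-butyldimethylsilyloxy)-3,7-dimethylocta-3,7-dienoyl]-3-[(dimethylamino)methyl]-5-ethenyloxolan-2-one (C8 ketone)
Conditions: PhI(OCOCF3)2, MeCN/H2O (9:1), 0 °C
Reagents that add atoms: water, O
Why: Oxidative dithiane hydrolysis with a hypervalent iodine reagent; the liberated acid protonates the amine, and the alkenes and silyl ether should tolerate the short exposure. The C6–O bond lies near the nodal plane of the C7 enol π system, so β-elimination of the lactone oxygen should be slow.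

Step 13
Reactants: 19 C8 ketone
Product: 20 (4R,5R)-4-[(1R,3E,6S)-6-(tert-butyldimethylsilyloxy)-1-hydroxy-3,7-dimethylocta-3,7-dien-1-yl]-3-[(dimethylamino)methyl]-5-ethenyloxolan-2-one (8R alcohol)
Conditions: (S)-2-methyl-CBS-oxazaborolidine (0.5 equiv), catecholborane, toluene, −78 °C
Reagents that add atoms: none
Why: Corey–Bakshi–Shibata reduction; with the branched ring carbon C7 as the large group and the C9 methylene as the small one, the (S)-catalyst should deliver hydride to the face that gives 8R. Catecholborane spares the three alkenes and the lactone.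

Step 14
Reactants: 21 (2E)-2-methylbut-2-en-1-ol (tiglyl alcohol)
Product: 22 [(2S,3S)-2,3-dimethyloxiran-2-yl]methanol
Conditions: Ti(OiPr)4 (cat.), L-(+)-diisopropyl tartrate, t-BuOOH, 4 Å molecular sieves, CH2Cl2, −20 °C
Reagents that add atoms: tert-butyl hydroperoxide, CC(C)(C)OO
Why: Sharpless asymmetric epoxidation; with the natural L-(+)-tartrate, E-allylic alcohols give the (2S,3S) epoxy alcohols, which sets both centres of the C8 acyl group.

Step 15
Reactants: 22 [(2S,3S)-2,3-dimethyloxiran-2-yl]methanol
Product: 23 (2R,3S)-2,3-dimethyloxirane-2-carboxylic acid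
Conditions: RuCl3·xH2O (cat.), NaIO4, CCl4/MeCN/H2O, rt
Reagents that add atoms: water, O
Why: Catalytic ruthenium tetroxide oxidation of an epoxy alcohol to the glycidic acid, leaving the oxirane intact; the C2 descriptor changes to R by priority only, with no change of geometry.

Step 16
Reactants: 20 8R alcohol; 23 (2R,3S)-2,3-dimethyloxirane-2-carboxylic acid
Product: 25 8-O-[(2R,3S)-2,3-dimethyloxirane-2-carbonyl] ester of 20 (C3 silyl ether and Mannich base retained), via mixed anhydride 24 (not isolated)
Conditions: 23, 2,4,6-trichlorobenzoyl chloride, Et3N, THF, rt; then 20, DMAP, toluene, rt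
Reagents that add atoms: none
Why: Yamaguchi esterification, suited to a hindered secondary alcohol and an α-quaternary acid; C8 is acylated with retention and the acid has no epimerisable α-hydrogen.

Step 17
Reactants: 25 C8 ester (C3 silyl ether)
Product: 26 3-O-desilyl derivative of 25 (free 3S allylic alcohol)
Conditions: HF·pyridine, pyridine, THF, 0 °C → rt
Reagents that add atoms: none
Why: Fluoride cleavage of the secondary allylic silyl ether; the glycidic ester is deactivated towards acid opening and should survive. The step is placed before the acid-labile 1,10-epoxide and the Michael acceptor exist.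

Step 18
Reactants: 26 C3 alcohol (Mannich base)
Product: 28 α-methylene lactone triene (26 with C11=CH2 in place of the CH–CH2NMe2 unit), via trimethylammonium iodide 27 (not isolated)
Conditions: MeI, THF, rt; then aq. NaHCO3, EtOAc, rt
Reagents that add atoms: none
Why: Quaternisation followed by E1cB (Hofmann-type) elimination is the standard unmasking of an α-methylene lactone from its Mannich base; it is done only now, when C8 is an ester carbinol and C7–H is no longer activated towards migration of the alkene.

Step 19
Reactants: 28 α-methylene lactone triene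
Product: 29 (1R,10R)-1,10-epoxide of 28 (ring-closing diene)
Conditions: D-fructose-derived Shi ketone (0.3 equiv), Oxone, K2CO3, Bu4NHSO4, MeCN/dimethoxymethane–aq. Na2B4O7/Na2EDTA, 0 °C
Reagents that add atoms: potassium peroxymonosulfate (active component of Oxone), [K+].[O-]S(=O)(=O)OO
Why: Shi asymmetric epoxidation; the chiral dioxirane should attack the E-trisubstituted C1=C10 alkene through the spiro transition state that gives the (R,R)-epoxide, as for internal polyprenyl alkenes. The 1,1-disubstituted, monosubstituted and electron-poor alkenes should react far more slowly.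

Step 20
Reactants: 29 (1R,10R)-epoxy diene
Product: 30 (1R,3S,4Z,6R,7R,8R,10R)-1,10-epoxy-3-hydroxy-8-[(2R,3S)-2,3-dimethyloxirane-2-carbonyloxy]germacra-4,11(13)-dien-12,6-olide (macrocyclic 3-alcohol)
Conditions: second-generation Grubbs catalyst [(H2IMes)(PCy3)Cl2Ru=CHPh] (10–20 mol%), 1,4-benzoquinone (cat.), toluene (1 mM), 80 °C
Reagents that add atoms: none
Why: Ring-closing metathesis between the C6 vinyl group and the C4 isopropenyl group with loss of ethylene; the ten-membered ring should enforce the Z geometry and the free allylic hydroxyl should assist engagement of the hindered alkene. With C1=C10 already an epoxide there is no competing six-membered closure, and the α-methylene group cannot form a ring with either partner.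

Step 21
Reactants: 30 macrocyclic 3-alcohol; 31 (2R)-2-methylbutanoic acid
Product: 33 CNP0265335.3 (1R,3S,4Z,6R,7R,8R,10R)-1,10-epoxy-3-[(2R)-2-methylbutanoyloxy]-8-[(2R,3S)-2,3-dimethyloxirane-2-carbonyloxy]germacra-4,11(13)-dien-12,6-olide, via O-acylisourea 32 (not isolated)
Conditions: 31, N,N'-diisopropylcarbodiimide, DMAP (cat.), CH2Cl2, 0 °C → rt
Reagents that add atoms: none
Why: Steglich esterification of the allylic alcohol under near-neutral conditions; the epoxides and the methylene lactone should be untouched, and catalytic DMAP at low temperature should keep the α-stereocentre of the acid intact.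

## Compound list

1 | 2-methylprop-2-enal (methacrolein) | C=C(C)C=O | starting material
2 | (3S)-2-methylhexa-1,5-dien-3-ol | C=C(C)[C@@H](O)CC=C | intermediate
3 | (3S)-3-(tert-butyldimethylsilyloxy)-2-methylhexa-1,5-diene | C=C(C)[C@@H](O[Si](C)(C)C(C)(C)C)CC=C | intermediate
4 | (2E,5S)-5-(tert-butyldimethylsilyloxy)-2,6-dimethylhepta-2,6-dienal | C=C(C)[C@@H](O[Si](C)(C)C(C)(C)C)C/C=C(\C)C=O | intermediate
5 | (2E,5S)-5-(tert-butyldimethylsilyloxy)-2,6-dimethylhepta-2,6-dien-1-ol | C=C(C)[C@@H](O[Si](C)(C)C(C)(C)C)C/C=C(\C)CO | intermediate
6 | (2E,5S)-1-bromo-5-(tert-butyldimethylsilyloxy)-2,6-dimethylhepta-2,6-diene | C=C(C)[C@@H](O[Si](C)(C)C(C)(C)C)C/C=C(\C)CBr | intermediate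
7 | 1,3-dithiane | C1CSCSC1 | starting material
8 | 2-lithio-1,3-dithiane | [Li]C1SCCCS1 | intermediate
9 | 2-[(2E,5S)-5-(tert-butyldimethylsilyloxy)-2,6-dimethylhepta-2,6-dien-1-yl]-1,3-dithiane | C=C(C)[C@@H](O[Si](C)(C)C(C)(C)C)C/C=C(\C)CC1SCCCS1 | intermediate
10 | (5S)-5-(hydroxymethyl)furan-2(5H)-one | O=C1C=C[C@@H](CO)O1 | starting material
11 | (5S)-5-[(tert-butyldimethylsilyloxy)methyl]furan-2(5H)-one | O=C1C=C[C@@H](CO[Si](C)(C)C(C)(C)C)O1 | intermediate
12 | N,N-dimethylmethyleneiminium iodide (Eschenmoser's salt) | C=[N+](C)C.[I-] | starting material
13 | 2-lithio derivative of 9 | C=C(C)[C@@H](O[Si](C)(C)C(C)(C)C)C/C=C(\C)CC1([Li])SCCCS1 | intermediate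
14 | lithium enolate of the 6,7-trans conjugate adduct | [Li]OC1=C[C@H](C2(C/C(C)=C/C[C@H](O[Si](C)(C)C(C)(C)C)C(C)=C)SCCCS2)[C@@H](CO[Si](C)(C)C(C)(C)C)O1 | intermediate
15 | (4S,5S)-5-[(tert-butyldimethylsilyloxy)methyl]-3-[(dimethylamino)methyl]-4-{2-[(2E,5S)-5-(tert-butyldimethylsilyloxy)-2,6-dimethylhepta-2,6-dien-1-yl]-1,3-dithian-2-yl}oxolan-2-one (C11 epimers) | O=C1O[C@H](CO[Si](C)(C)C(C)(C)C)[C@@H](C2(C/C(C)=C/C[C@H](O[Si](C)(C)C(C)(C)C)C(C)=C)SCCCS2)C1CN(C)C | intermediate
16 | 5-(hydroxymethyl) analogue of 15 (C5 primary alcohol) | O=C1O[C@H](CO)[C@@H](C2(C/C(C)=C/C[C@H](O[Si](C)(C)C(C)(C)C)C(C)=C)SCCCS2)C1CN(C)C | intermediate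
17 | 5-formyl analogue of 15 (C5 aldehyde) | O=C1O[C@H](C=O)[C@@H](C2(C/C(C)=C/C[C@H](O[Si](C)(C)C(C)(C)C)C(C)=C)SCCCS2)C1CN(C)C | intermediate
18 | 5-ethenyl analogue of 15 (C6 vinyl lactone) | O=C1O[C@H](C=C)[C@@H](C2(C/C(C)=C/C[C@H](O[Si](C)(C)C(C)(C)C)C(C)=C)SCCCS2)C1CN(C)C | intermediate
19 | (4S,5R)-4-[(3E,6S)-6-(tert-butyldimethylsilyloxy)-3,7-dimethylocta-3,7-dienoyl]-3-[(dimethylamino)methyl]-5-ethenyloxolan-2-one (C8 ketone) | O=C1O[C@H](C=C)[C@@H](C(=O)C/C(C)=C/C[C@H](O[Si](C)(C)C(C)(C)C)C(C)=C)C1CN(C)C | intermediate
20 | (4R,5R)-4-[(1R,3E,6S)-6-(tert-butyldimethylsilyloxy)-1-hydroxy-3,7-dimethylocta-3,7-dien-1-yl]-3-[(dimethylamino)methyl]-5-ethenyloxolan-2-one (8R alcohol) | O=C1O[C@H](C=C)[C@@H]([C@H](O)C/C(C)=C/C[C@H](O[Si](C)(C)C(C)(C)C)C(C)=C)C1CN(C)C | intermediate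
21 | (2E)-2-methylbut-2-en-1-ol (tiglyl alcohol) | C/C=C(\C)CO | starting material
22 | [(2S,3S)-2,3-dimethyloxiran-2-yl]methanol | OC[C@]1(C)O[C@H]1C | intermediate
23 | (2R,3S)-2,3-dimethyloxirane-2-carboxylic acid | OC(=O)[C@]1(C)O[C@H]1C | intermediate
24 | (2R,3S)-2,3-dimethyloxirane-2-carboxylic 2,4,6-trichlorobenzoic anhydride | O=C(OC(=O)[C@]1(C)O[C@H]1C)c1c(Cl)cc(Cl)cc1Cl | intermediate
25 | 8-O-[(2R,3S)-2,3-dimethyloxirane-2-carbonyl] ester of 20 | O=C1O[C@H](C=C)[C@@H]([C@H](OC(=O)[C@]2(C)O[C@H]2C)C/C(C)=C/C[C@H](O[Si](C)(C)C(C)(C)C)C(C)=C)C1CN(C)C | intermediate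
26 | 3-O-desilyl derivative of 25 (free 3S alcohol) | O=C1O[C@H](C=C)[C@@H]([C@H](OC(=O)[C@]2(C)O[C@H]2C)C/C(C)=C/C[C@H](O)C(C)=C)C1CN(C)C | intermediate
27 | N-methyl quaternary ammonium iodide of 26 | O=C1O[C@H](C=C)[C@@H]([C@H](OC(=O)[C@]2(C)O[C@H]2C)C/C(C)=C/C[C@H](O)C(C)=C)C1C[N+](C)(C)C.[I-] | intermediate
28 | α-methylene lactone triene (C11=C13 unveiled) | O=C1O[C@H](C=C)[C@@H]([C@H](OC(=O)[C@]2(C)O[C@H]2C)C/C(C)=C/C[C@H](O)C(C)=C)C1=C | intermediate
29 | (1R,10R)-1,10-epoxide of 28 | O=C1O[C@H](C=C)[C@@H]([C@H](OC(=O)[C@]2(C)O[C@H]2C)C[C@@]2(C)O[C@@H]2C[C@H](O)C(C)=C)C1=C | intermediate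
30 | (1R,3S,4Z,6R,7R,8R,10R)-1,10-epoxy-3-hydroxy-8-[(2R,3S)-2,3-dimethyloxirane-2-carbonyloxy]germacra-4,11(13)-dien-12,6-olide | C=C1C(=O)O[C@@H]2/C=C(/C)[C@@H](O)C[C@H]3O[C@]3(C)C[C@@H](OC(=O)[C@]3(C)O[C@H]3C)[C@@H]12 | intermediate
31 | (2R)-2-methylbutanoic acid | CC[C@@H](C)C(=O)O | starting material
32 | O-acylisourea from 31 and N,N'-diisopropylcarbodiimide | CC[C@@H](C)C(=O)OC(=NC(C)C)NC(C)C | intermediate
33 | CNP0265335.3 | C=C1C(=O)O[C@@H]2/C=C(/C)[C@@H](OC(=O)[C@H](C)CC)C[C@H]3O[C@]3(C)C[C@@H](OC(=O)[C@]3(C)O[C@H]3C)[C@@H]12 | target

## Step count and risk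

Total: 21 steps. Longest linear sequence: 18 steps (steps 1–6, 8–13 and 16–21). Steps 7 and 14–15 are side branches.

**Step 8 (key step).** The lithiated dithiane is strongly basic, so deprotonation of the butenolide at C6 and 1,2-addition may compete with conjugate addition. Proton transfer may also outrun capture of the enolate by the sparingly soluble iminium salt. Fallback: separate the two bond formations. Starting from 9 and 11, the lithium enolate 14 is silylated with TMSCl to the silyl ketene acetal F1. After removal of the lithium salts, F1 is aminomethylated with 12 in CH2Cl2, a Mukaiyama–Mannich-type reaction known for silyl ketene acetals and Eschenmoser's salt. The sequence rejoins the route at 15.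

**Step 20 (ring-closing metathesis).** The strained ten-membered ring may close more slowly than the diene oligomerises. The hindered, allylically oxygenated 1,1-disubstituted alkene may engage poorly, the free allylic alcohol may isomerise to a ketone through ruthenium hydrides, and the geometry may not be purely Z. Fallback: reverse the order of ring closure and acylation. Starting from 29, the C3 hydroxyl is esterified with 31 (carbodiimide, DMAP) to the fully acylated diene F4. F4 is then closed by metathesis as the last step and rejoins the route at 33. This removes the isomerisable alcohol and closes the ring on the natural substitution pattern. Because C4 and C5 come from fixed fragments, a non-metathetic closure at another ring bond would require a redesigned arm.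

**Step 19 (Shi epoxidation).** The buffered aqueous oxidant may add to or hydrolyse the exposed methylene lactone and the esters, and the existing C8 centre may erode catalyst control. Fallback: epoxidise before the Michael acceptor exists. Starting from 26, the same ketone-catalysed Oxone oxidation with extra oxidant converts the amine to its N-oxide while the C1=C10 alkene is epoxidised, giving F3. Gentle warming then brings about Cope elimination, a known route from Mannich-base N-oxides to α-methylene lactones, and the sequence rejoins at 29.

**Step 13 (C8 reduction).** The catalyst may not distinguish well between the ring carbon C7 and the C9 methylene, or the substrate bias may oppose it, which would give poor selectivity at C8. The ketone may also epimerise at C7 if the reduction is slow. Fallback: let the substrate decide and correct at the esterification. Starting from 19, reduction with NaBH4/CeCl3 at −78 °C may favour the 8S alcohol F2. In that case F2 is esterified with acid 23 under Mitsunobu conditions (PPh3, diisopropyl azodicarboxylate) with inversion, and the sequence rejoins at 25.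

## Further compounds

F1 | step 8 | trimethylsilyl ketene acetal of the 6,7-trans conjugate adduct | C[Si](C)(C)OC1=C[C@H](C2(C/C(C)=C/C[C@H](O[Si](C)(C)C(C)(C)C)C(C)=C)SCCCS2)[C@@H](CO[Si](C)(C)C(C)(C)C)O1
F2 | step 13 | 8S epimer of alcohol 20 | O=C1O[C@H](C=C)[C@@H]([C@@H](O)C/C(C)=C/C[C@H](O[Si](C)(C)C(C)(C)C)C(C)=C)C1CN(C)C
F3 | step 19 | N-oxide of 26 with the (1R,10R)-1,10-epoxide | O=C1O[C@H](C=C)[C@@H]([C@H](OC(=O)[C@]2(C)O[C@H]2C)C[C@@]2(C)O[C@@H]2C[C@H](O)C(C)=C)C1C[N+](C)(C)[O-]
F4 | step 20 | 3-O-[(2R)-2-methylbutanoyl] ester of diene 29 | O=C1O[C@H](C=C)[C@@H]([C@H](OC(=O)[C@]2(C)O[C@H]2C)C[C@@]2(C)O[C@@H]2C[C@H](OC(=O)[C@H](C)CC)C(C)=C)C1=C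
A1 | alternative 1 | trans-fused α-methylene lactone with C3 (R)-2-methylbutanoate, C8 triethylsilyl ether and E-C1=C10 | C=C1C(=O)O[C@@H]2/C=C(/C)[C@@H](OC(=O)[C@H](C)CC)C/C=C(\C)C[C@@H](O[Si](CC)(CC)CC)[C@@H]12
A2 | alternative 2 | ten-membered (1E,4Z)-dien-6-one with C3 tert-butyldimethylsilyl ether and C8 4-methoxybenzyl ether | O=C1/C=C(/C)[C@@H](O[Si](C)(C)C(C)(C)C)C/C=C(\C)C[C@@H](OCc2ccc(OC)cc2)C1
A3 | alternative 3 | trans-fused ten-membered lactone without the methylene (C3 tert-butyldimethylsilyl ether, C8 4-methoxybenzyl ether) | O=C1O[C@@H]2/C=C(/C)[C@@H](O[Si](C)(C)C(C)(C)C)C/C=C(\C)C[C@@H](OCc3ccc(OC)cc3)[C@H]2C1
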